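**Retrosynthetic overview**
1. The C1=N ring closes last, by condensation of an ortho-acetyl (R)-2-aminopropyl arene. The acetyl group enters by ortho-lithiation at the only free position ortho to the OMe, which avoids the para-selective Bischler–Napieralski closure.
2. The biaryl bond C7–C1' comes from a Suzuki–Miyaura coupling of an anisyl boronate (made in the flask from the aryl bromide) with 1-bromo-4,5-dimethoxy-2-methylnaphthalene.
3. Key step: the substituted naphthalene ring is built by a [4+2] cycloaddition of 3-methoxybenzyne with the vinylketene silyl acetal of methyl 3-methylbut-2-enoate. O-Methylation and para-bromination then give the naphthyl bromide.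
4. The C3 stereocentre is bought as the D-alanine-derived cyclic sulfamidate and carried in by Grignard opening at its CH2–O carbon.
5. Ring order: naphthalene ring (cycloaddition), then the biaryl, then the nitrogen ring.

Assumption: the SMILES defines only C3 (R); the biaryl axis has no descriptor, so it is left uncontrolled and compounds 15 to 19 are carried as the mixture of atropo-diastereomers.

**Step 1**
Reactants: 1 methyl 3-methylbut-2-enoate
Product: 2 1-methoxy-3-methyl-1-(trimethylsilyloxy)buta-1,3-diene
Conditions: LiN(i-Pr)2 (1.1 equiv), THF, −78 °C; Me3SiCl, −78 °C → rt; distil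
Reagents that add atoms: chlorotrimethylsilane, C[Si](C)(C)Cl
Why: Kinetic γ-deprotonation of the senecioate gives the extended enolate, which is O-silylated to the vinylketene silyl acetal (silyl dienolate formation); no stereocentre is involved.

**Step 2**
Reactants: 2 1-methoxy-3-methyl-1-(trimethylsilyloxy)buta-1,3-diene; 3 3-methoxy-2-(trimethylsilyl)phenyl trifluoromethanesulfonate
Product: 6 8-methoxy-3-methylnaphthalen-1-ol, via 3-methoxybenzyne 4 (not isolated), via silyl ketal cycloadduct 5 (not isolated)
Conditions: CsF (3 equiv), 2 (2 equiv), MeCN, 0 °C → rt; then 1 M HCl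
Reagents that add atoms: none
Why: Fluoride-induced 1,2-elimination gives the aryne, which undergoes a Diels–Alder [4+2] cycloaddition with the diene; the nucleophilic CH2 terminus bonds to the aryne carbon meta to OMe, so the acetal carbon ends peri to OMe, and loss of the silyl group and methanol aromatises the adduct to the naphthol.

**Step 3**
Reactants: 6 8-methoxy-3-methylnaphthalen-1-ol
Product: 7 1,8-dimethoxy-3-methylnaphthalene
Conditions: MeI, K2CO3, DMF, 50 °C
Reagents that add atoms: iodomethane, CI
Why: Williamson O-methylation of the naphthoxide.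

**Step 4**
Reactants: 7 1,8-dimethoxy-3-methylnaphthalene
Product: 8 1-bromo-4,5-dimethoxy-2-methylnaphthalene
Conditions: NBS (1.0 equiv), MeCN, 0 °C → rt, dark
Reagents that add atoms: N-bromosuccinimide, O=C1CCC(=O)N1Br
Why: Electrophilic aromatic bromination at the α-position para to the OMe of the methyl-bearing ring (C4 of 7), which is activated by both the para-OMe and the ortho-methyl group.

**Step 5**
Reactants: 9 1-bromo-4-iodo-2-methoxybenzene; 10 tert-butyl (4R)-4-methyl-1,2,3-oxathiazolidine-3-carboxylate 2,2-dioxide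
Product: 13 tert-butyl (R)-[1-(4-bromo-3-methoxyphenyl)propan-2-yl]carbamate, via aryl Grignard reagent 11 (not isolated), via N-sulfamate salt 12 (not isolated)
Conditions: 9, i-PrMgCl·LiCl (1.05 equiv), THF, −20 °C; then CuI (10 mol %), 10 (0.9 equiv), −20 °C → rt; then 1 M HCl (aq), rt, 30 min
Reagents that add atoms: none
Why: Iodine–magnesium exchange is selective for the C–I bond, and copper-catalysed SN2 opening of the cyclic sulfamidate at its primary CH2–O carbon leaves the D-alanine-derived stereocentre untouched (R retained); dilute acid hydrolyses the N-sulfamate.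

**Step 6**
Reactants: 13 tert-butyl (R)-[1-(4-bromo-3-methoxyphenyl)propan-2-yl]carbamate; 8 1-bromo-4,5-dimethoxy-2-methylnaphthalene
Product: 15 tert-butyl (R)-{1-[4-(4,5-dimethoxy-2-methylnaphthalen-1-yl)-3-methoxyphenyl]propan-2-yl}carbamate, via pinacol boronate 14 (not isolated)
Conditions: 13, B2pin2 (1.05 equiv), Pd(OAc)2 (4 mol %), SPhos (8 mol %), KOAc, 1,4-dioxane, 90 °C; then 8, K3PO4, H2O, 100 °C
Reagents that add atoms: none
Why: One-pot Miyaura borylation of the less hindered bromide followed by Suzuki–Miyaura coupling, with the bulky electron-rich biarylphosphine enabling the tri-ortho-substituted biaryl; the remote stereocentre is not affected.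

**Step 7**
Reactants: 15 tert-butyl (R)-{1-[4-(4,5-dimethoxy-2-methylnaphthalen-1-yl)-3-methoxyphenyl]propan-2-yl}carbamate
Product: 19 (3R)-7-(4,5-dimethoxy-2-methylnaphthalen-1-yl)-8-methoxy-1,3-dimethyl-3,4-dihydroisoquinoline (CNP0168311.1), via dilithiated carbamate 16 (not isolated), via Boc amino ketone 17 (not isolated), via free amino ketone 18 (not isolated)
Conditions: n-BuLi (2.5 equiv), Et2O, 0 °C → rt; MeC(O)N(OMe)Me, −78 → 0 °C; then 4 M HCl in 1,4-dioxane, rt; aq. NaHCO3
Reagents that add atoms: N-methoxy-N-methylacetamide, CC(=O)N(C)OC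
Why: Directed ortho-metalation at the only free position ortho to the anisole OMe, which is also flanked by the N-lithiated carbamate side chain, then Weinreb ketone synthesis; acid removes the Boc group and the amine condenses with the ketone to the six-membered cyclic ketimine, with C3 never touched.

**Compound list**
1 | methyl 3-methylbut-2-enoate | COC(=O)C=C(C)C | starting material
2 | 1-methoxy-3-methyl-1-(trimethylsilyloxy)buta-1,3-diene (geometry at C1=C2 irrelevant) | COC(O[Si](C)(C)C)=CC(C)=C | intermediate
3 | 3-methoxy-2-(trimethylsilyl)phenyl trifluoromethanesulfonate | COc1cccc(OS(=O)(=O)C(F)(F)F)c1[Si](C)(C)C | starting material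
4 | 3-methoxybenzyne | COC1=CC=CC#C1 | intermediate
5 | 1,8-dimethoxy-3-methyl-1-(trimethylsilyloxy)-1,4-dihydronaphthalene (racemic ketal carbon, lost on aromatisation) | COc1cccc2c1C(OC)(O[Si](C)(C)C)C=C(C)C2 | intermediate
6 | 8-methoxy-3-methylnaphthalen-1-ol | COc1cccc2cc(C)cc(O)c12 | intermediate
7 | 1,8-dimethoxy-3-methylnaphthalene | COc1cccc2cc(C)cc(OC)c12 | intermediate
8 | 1-bromo-4,5-dimethoxy-2-methylnaphthalene | COc1cccc2c(Br)c(C)cc(OC)c12 | intermediate
9 | 1-bromo-4-iodo-2-methoxybenzene | COc1cc(I)ccc1Br | starting material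
10 | tert-butyl (4R)-4-methyl-1,2,3-oxathiazolidine-3-carboxylate 2,2-dioxide (from D-alaninol) | C[C@@H]1COS(=O)(=O)N1C(=O)OC(C)(C)C | starting material
11 | (4-bromo-3-methoxyphenyl)magnesium chloride | COc1cc([Mg]Cl)ccc1Br | intermediate
12 | chloromagnesium (R)-N-Boc-N-[1-(4-bromo-3-methoxyphenyl)propan-2-yl]sulfamate | C[C@H](Cc1ccc(Br)c(OC)c1)N(C(=O)OC(C)(C)C)S(=O)(=O)O[Mg]Cl | intermediate
13 | tert-butyl (R)-[1-(4-bromo-3-methoxyphenyl)propan-2-yl]carbamate | C[C@H](Cc1ccc(Br)c(OC)c1)NC(=O)OC(C)(C)C | intermediate
14 | tert-butyl (R)-{1-[3-methoxy-4-(4,4,5,5-tetramethyl-1,3,2-dioxaborolan-2-yl)phenyl]propan-2-yl}carbamate | C[C@H](Cc1ccc(B2OC(C)(C)C(C)(C)O2)c(OC)c1)NC(=O)OC(C)(C)C | intermediate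
15 | tert-butyl (R)-{1-[4-(4,5-dimethoxy-2-methylnaphthalen-1-yl)-3-methoxyphenyl]propan-2-yl}carbamate (both axis orientations) | C[C@H](Cc1ccc(-c2c(C)cc(OC)c3c(OC)cccc23)c(OC)c1)NC(=O)OC(C)(C)C | intermediate
16 | N,C2-dilithio derivative of 15 (aryl lithium between OMe and the side chain, N-lithio carbamate) | C[C@H](Cc1ccc(-c2c(C)cc(OC)c3c(OC)cccc23)c(OC)c1[Li])N([Li])C(=O)OC(C)(C)C | intermediate
17 | tert-butyl (R)-{1-[2-acetyl-4-(4,5-dimethoxy-2-methylnaphthalen-1-yl)-3-methoxyphenyl]propan-2-yl}carbamate | C[C@H](Cc1ccc(-c2c(C)cc(OC)c3c(OC)cccc23)c(OC)c1C(C)=O)NC(=O)OC(C)(C)C | intermediate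
18 | 1-{6-[(2R)-2-aminopropyl]-3-(4,5-dimethoxy-2-methylnaphthalen-1-yl)-2-methoxyphenyl}ethanone | C[C@H](Cc1ccc(-c2c(C)cc(OC)c3c(OC)cccc23)c(OC)c1C(C)=O)N | intermediate
19 | (3R)-7-(4,5-dimethoxy-2-methylnaphthalen-1-yl)-8-methoxy-1,3-dimethyl-3,4-dihydroisoquinoline | COc1c(-c2c(C)cc(OC)c3c(OC)cccc23)ccc2c1C(C)=N[C@H](C)C2 | target

**Step count**
Total: 7 steps. Longest linear sequence: 6 steps (steps 1, 2, 3, 4, 6, 7).

**Steps most likely to fail, with fallbacks**

Step 7 is the most exposed. The two naphthyl OMe groups offer competing ortho-lithiation sites, and the hindered aryllithium may enolise the Weinreb amide instead of adding to it. The fallback closes the nitrogen ring before the biaryl bond is made, so that the lithiation runs on a simple anisole. It sets out from 10 (and uses 8) and comes back to the route at 19. Commercial 4-bromo-1-chloro-2-methoxybenzene is converted with i-PrMgCl·LiCl into (4-chloro-3-methoxyphenyl)magnesium chloride F1. This opens 10 (CuI cat., then 1 M HCl) to tert-butyl (R)-[1-(4-chloro-3-methoxyphenyl)propan-2-yl]carbamate F2. Lithiation between OMe and the side chain (s-BuLi, TMEDA, THF, −78 °C; the chloride is meta to the lithiated carbon, so no aryne can form), acetylation with N-methoxy-N-methylacetamide and HCl treatment give (R)-7-chloro-8-methoxy-1,3-dimethyl-3,4-dihydroisoquinoline F3. Separately, 8 is converted (n-BuLi, THF, −78 °C; B(OMe)3; aq. HCl) into (4,5-dimethoxy-2-methylnaphthalen-1-yl)boronic acid F4. Suzuki–Miyaura coupling of F3 with F4 (Pd(OAc)2, SPhos, K3PO4, toluene/H2O, 100 °C) gives 19.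

Step 2 may suffer from fluoride attack on the silyl ketene acetal or from [2+2] addition at the acetal double bond. The fallback drops both the silyl diene and the fluoride and replaces the concerted cycloaddition by a stepwise anionic annulation. It sets out from 1 and comes back at 6. Treating 1 with LiN(i-Pr)2 (3 equiv, THF, −78 °C) gives lithium 1-methoxy-3-methylbuta-1,3-dien-1-olate F5. 3-Bromoanisole is added and the mixture is warmed to rt; the excess amide base generates the same aryne 4, the γ-carbon of the dienolate adds meta to OMe, and the resulting aryl anion closes onto the ester to give 6 after acidic work-up.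

Step 4 may give some bromination at C5 (the other ring) or at C2. The fallback lets the free naphthol control the position of the halogen instead of the methyl ether. It sets out from 6 and comes back at 8. NBS (MeCN, −20 °C) brominates para to the OH, on the far more activated phenolic ring, to give 4-bromo-8-methoxy-3-methylnaphthalen-1-ol F6, and O-methylation (MeI, K2CO3, DMF) gives 8.

**Further compounds**
F1 | step 7 | (4-chloro-3-methoxyphenyl)magnesium chloride | COc1cc([Mg]Cl)ccc1Cl
F2 | step 7 | tert-butyl (R)-[1-(4-chloro-3-methoxyphenyl)propan-2-yl]carbamate | C[C@H](Cc1ccc(Cl)c(OC)c1)NC(=O)OC(C)(C)C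
F3 | step 7 | (R)-7-chloro-8-methoxy-1,3-dimethyl-3,4-dihydroisoquinoline | COc1c(Cl)ccc2c1C(C)=N[C@H](C)C2
F4 | step 7 | (4,5-dimethoxy-2-methylnaphthalen-1-yl)boronic acid | COc1cccc2c(B(O)O)c(C)cc(OC)c12
F5 | step 2 | lithium 1-methoxy-3-methylbuta-1,3-dien-1-olate | [Li]OC(OC)=CC(C)=C
F6 | step 4 | 4-bromo-8-methoxy-3-methylnaphthalen-1-ol | COc1cccc2c(Br)c(C)cc(O)c12
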